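**Retrosynthetic overview**
1. Last disconnection: the benzylic ester C–O bond, made by enzymatic acyl transfer to the only aliphatic hydroxyl while both phenols stay free.
2. The benzylic alcohol comes from an aryl aldehyde; the formyl group is kept until then because it steers the key coupling.
3. Key disconnection: the diaryl ether C–O bond between C2 of ring A (as its bromide) and one oxygen of the symmetric ring B 1,3-diol, copper-catalysed with a transient imine ligand.
4. The C2–Br bond of ring A comes from bromination ortho to the free OH and para to the OMe of a bought hydroxy-methoxy-benzaldehyde.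
5. Ring order: no ring is built; rings A and B are both bought as benzenes, ring A is functionalised first and then joined to ring B.

Assumption: the target has no stereocentre and no stereogenic double bond, so the achiral compound itself is the "single enantiomer" asked for.

**Route**

Step 1
Reactants: 1 3-hydroxy-5-methoxybenzaldehyde
Product: 2 2-bromo-3-hydroxy-5-methoxybenzaldehyde
Conditions: NBS (1.0 equiv), i-Pr2NH (10 mol %), CH2Cl2, −20 to 0 °C
Reagents that add atoms: N-bromosuccinimide, O=C1CCC(=O)N1Br
Why: Amine-mediated electrophilic aromatic bromination (the N-bromoamine formed from NBS and i-Pr2NH is hydrogen-bonded to the phenol and delivers bromine ortho to it) should pick C2, the only position that is both ortho to the OH and para to the OMe, whereas C4 lies between two oxygens and C6 is para to the OH and out of reach of the delivery; the formyl-deactivated ring stops at monobromination and no stereocentre is formed.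

Step 2
Reactants: 2 2-bromo-3-hydroxy-5-methoxybenzaldehyde; 3 orcinol (5-methylbenzene-1,3-diol, 4 equiv)
Product: 6 3-hydroxy-2-(3-hydroxy-5-methylphenoxy)-5-methoxybenzaldehyde, via bromo aldimine 4 (not isolated), via aryloxy aldimine 5 (not isolated)
Conditions: CuI (10 mol %), 2-amino-2-methylpropanoic acid (30 mol %), K3PO4 (3 equiv), DMSO, 80 °C, N2; then 1 M HCl, rt
Reagents that add atoms: none
Why: Proposed new method: a transient-ligand-directed Ullmann etherification in which 2-amino-2-methylpropanoic acid condenses reversibly with the formyl group of 2 to give the α-imino carboxylate 4 (no α-hydrogen, so no transamination, and a hindered nitrogen that resists N-arylation), whose imine nitrogen and carboxylate bind monovalent copper and hold it beside the doubly flanked C2–Br bond, so that oxidative addition to a five-membered aza-cupracycle of trivalent copper becomes feasible despite the electron-rich ortho-phenoxide, after which the monopotassium salt of symmetric orcinol (either oxygen gives the same product, the excess suppresses double arylation) exchanges onto copper, C–O reductive elimination gives 5, and the water released in the condensation hydrolyses 5 to 6 and returns the amino acid; the closest known reaction types are the Hurtley-type ortho-carboxylate- and ortho-carbonyl-assisted Ullmann diaryl ether synthesis and transient-directing-group C–H functionalisation of benzaldehydes; no stereocentre is formed.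

Step 3
Reactants: 6 3-hydroxy-2-(3-hydroxy-5-methylphenoxy)-5-methoxybenzaldehyde
Product: 7 3-(hydroxymethyl)-2-(3-hydroxy-5-methylphenoxy)-5-methoxyphenol
Conditions: NaBH4 (1.5 equiv), MeOH–THF (1:1), 0 °C; then sat. aq. NH4Cl
Reagents that add atoms: none
Why: Chemoselective borohydride reduction of the aryl aldehyde to the benzylic alcohol; the phenols, the diaryl ether and the methyl ether are inert to NaBH4 and no stereocentre is formed.

Step 4
Reactants: 7 3-(hydroxymethyl)-2-(3-hydroxy-5-methylphenoxy)-5-methoxyphenol; 8 vinyl palmitate (ethenyl hexadecanoate, 3 equiv)
Product: 9 Betaethrin H, [3-hydroxy-2-(3-hydroxy-5-methylphenoxy)-5-methoxyphenyl]methyl hexadecanoate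
Conditions: immobilised Candida antarctica lipase B, 2-methyl-2-butanol, 4 Å MS, 45 °C
Reagents that add atoms: none
Why: Lipase-catalysed irreversible transesterification (acyl-enzyme from the vinyl ester, which leaves as acetaldehyde) acylates the primary benzylic hydroxyl and leaves both phenolic hydroxyls untouched, as in known lipase acylations of hydroxybenzyl alcohols with fatty acid vinyl esters; no stereocentre is involved.

**Compound list**
1 | 3-hydroxy-5-methoxybenzaldehyde | O=Cc1cc(OC)cc(O)c1 | starting material
2 | 2-bromo-3-hydroxy-5-methoxybenzaldehyde | O=Cc1cc(OC)cc(O)c1Br | intermediate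
3 | orcinol (5-methylbenzene-1,3-diol) | Cc1cc(O)cc(O)c1 | starting material
4 | bromo aldimine, 2-{[(E)-(2-bromo-3-hydroxy-5-methoxyphenyl)methylidene]amino}-2-methylpropanoic acid | OC(=O)C(C)(C)/N=C/c1cc(OC)cc(O)c1Br | intermediate
5 | aryloxy aldimine, 2-({(E)-[3-hydroxy-2-(3-hydroxy-5-methylphenoxy)-5-methoxyphenyl]methylidene}amino)-2-methylpropanoic acid | OC(=O)C(C)(C)/N=C/c1cc(OC)cc(O)c1Oc1cc(C)cc(O)c1 | intermediate
6 | 3-hydroxy-2-(3-hydroxy-5-methylphenoxy)-5-methoxybenzaldehyde | O=Cc1cc(OC)cc(O)c1Oc1cc(C)cc(O)c1 | intermediate
7 | 3-(hydroxymethyl)-2-(3-hydroxy-5-methylphenoxy)-5-methoxyphenol | OCc1cc(OC)cc(O)c1Oc1cc(C)cc(O)c1 | intermediate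
8 | vinyl palmitate (ethenyl hexadecanoate) | CCCCCCCCCCCCCCCC(=O)OC=C | starting material
9 | Betaethrin H, [3-hydroxy-2-(3-hydroxy-5-methylphenoxy)-5-methoxyphenyl]methyl hexadecanoate (achiral) | CCCCCCCCCCCCCCCC(=O)OCc1cc(OC)cc(O)c1Oc1cc(C)cc(O)c1 | target

**Count**
Total step count: 4. Longest linear sequence: 4 steps (1 → 2 → 6 → 7 → 9).

**Three steps most likely to fail**

Step 2 (the proposed new coupling) may stall because the bromide is flanked on both sides and carries a free ortho-phenoxide, or because the amino acid is consumed. The fallback uses known chemistry, sets out from 2 and comes back to the route at 6. The phenol of 2 is capped with MOMCl and i-Pr2NEt in CH2Cl2 to give 2-bromo-5-methoxy-3-(methoxymethoxy)benzaldehyde F3. This protected bromide is coupled with orcinol 3 (3 equiv) under an established ancillary-ligand Ullmann protocol for hindered partners (CuI, picolinic acid, K3PO4, DMSO, 90 °C), which does not depend on the formyl group as a binding site, to give 2-(3-hydroxy-5-methylphenoxy)-5-methoxy-3-(methoxymethoxy)benzaldehyde F4. The acetal is then removed with 2 M HCl in THF at 40 °C to give 6.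

Step 1 may give a mixture of the C2, C6 and C4 bromides. The fallback changes the directing principle from delivery by the phenol to control by the methoxy group; it sets out from 1 and comes back at 2. Acetylation of 1 (Ac2O, pyridine, rt) gives 3-formyl-5-methoxyphenyl acetate F1, in which the acetoxy group is only a weak director. NBS in MeCN then brominates para to the methoxy group, as m-anisaldehyde does, to give 2-bromo-3-formyl-5-methoxyphenyl acetate F2. Methanolysis with catalytic K2CO3 in MeOH at 0 °C frees the phenol and gives 2.

Step 4 may be slow on the benzylic alcohol beside the aryloxy group, or may give some phenol ester. The fallback activates the alcohol instead of the acyl donor; it sets out from 7 and comes back at 9. A Mitsunobu esterification with palmitic acid (1.1 equiv), PPh3 and DIAD in THF at 0 °C to rt is used: the carboxylic acid is far more acidic than the phenols, so it alone is deprotonated by the betaine and displaces the activated primary oxygen, a known chemoselective way to esterify phenolic alcohols. New compounds on this way: none F0.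

**Further compounds**
F1 | step 1 | 3-formyl-5-methoxyphenyl acetate | CC(=O)Oc1cc(OC)cc(C=O)c1
F2 | step 1 | 2-bromo-3-formyl-5-methoxyphenyl acetate | CC(=O)Oc1cc(OC)cc(C=O)c1Br
F3 | step 2 | 2-bromo-5-methoxy-3-(methoxymethoxy)benzaldehyde | O=Cc1cc(OC)cc(OCOC)c1Br
F4 | step 2 | 2-(3-hydroxy-5-methylphenoxy)-5-methoxy-3-(methoxymethoxy)benzaldehyde | O=Cc1cc(OC)cc(OCOC)c1Oc1cc(C)cc(O)c1
F0 | step 4 | none | none
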